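The rate constants were chosen freely; the result is computed.

A small charge of partner, 0.105 M against 0.15 M of substrate, has two roads in these flasks, and what takes the road to target can go on to over-reaction product.

in all of them: time 6.0 d
- east: substrate 0.15 M; partner 0.105 M (fed, over 4.0 d); the addition at 70 °C, then warmed to 110 °C; the feed brings no volume worth counting
- north: substrate 0.15 M; partner 0.105 M; everything together at the start at 70 °C, warmed to 110 °C at 4.0 d
- north-east: substrate 0.15 M (fed, over 4.0 d); partner 0.105 M; all else is in the flask from the start; the feed brings no volume worth counting; temperature 110 °C
- west: substrate 0.15 M; partner 0.105 M; everything together at the start; temperature 110 °C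
- south-east: substrate 0.15 M; partner 0.105 M (fed, over 10 h); all else is in the flask from the start; the feed brings no volume worth counting; temperature 110 °C

    substrate + partner → target (k1 = 0.80 M⁻¹ h⁻¹, Ea1 = 77.0 kJ mol⁻¹)
    2 partner → side product (k2 = 0.71 M⁻¹ h⁻¹, Ea2 = 106 kJ mol⁻¹)
    target → over-reaction product (k3 = 0.028 h⁻¹, Ea3 = 125 kJ mol⁻¹)
    (constants at 110 °C)

- for a step with 2 of a species take k times the square, and two of it per event
- the list of constants is for 110 °C, to be carried to other temperatures by the activation energies

- which flask leads in amount of over-reaction product, in percent of the substrate charged ("all alike" within 1.5 percentage points) (east / north / north-east / west / south-east / all alike)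
- how much over-reaction product is there at the end, in percent of the substrate charged: east
- how much over-reaction product is there at the end, in percent of the substrate charged: north
- how much over-reaction product is there at the end, in percent of the substrate charged: north-east
- how much over-reaction product is there at the end, in percent of the substrate charged: west
- how much over-reaction product is there at the end, in percent of the substrate charged: south-east

- I wrote the balance of the two roads first: each substrate lost costs one partner, plus split × c(partner)/c(substrate) more partner lost to side product. The split (selectivity factor) is 2 times the constant of the partner's coupling over that of the main step, 1.77 at 110 °C, and time drops out of the ratio.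
- A split of one is my statistical zero, where the two losses of partner are equal at equal concentrations. Batch substrate left at the end of partner is then exp(−c(partner)/c(substrate)) at the charges, 49.7%.
- For any other split, the batch fraction left is (1 + (split − 1)·c(partner)/c(substrate))^(−1/(split − 1)). At 110 °C it gave 57.2%, above zero, so west should make 42.8% target.
- But target is not yet over-reaction product. Its half-life of 1.0 d against 6.0 d leaves 1.77% of early target, so I put west at 42.1%.
- The cold flasks looked better, since at 70 °C the split falls to 0.614, and the rule at that split leaves 44.2% of the substrate.
- Yet they get 2.00 d hot, and hardly any target turns over in the cold 4.0 d, so I capped north at 41.2% and east at 41.2%.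
- In north-east, partner's coupling half-life of 6.71 h is far shorter than the feed, so partner couples while substrate trickles in. Substrate came in at 0.00156 M h⁻¹, so I let partner decay by coupling and stopped that picture at 40.0 h, where the main step's own loss, growing with the substrate piled up, has cut partner by a factor e. Summing the main rate up to that time, with substrate taken as unconsumed and partner as thinned by coupling, gave 15.8% target. The sharp stop is crude, but with the survival of 1.77% over the full 6.0 d it put north-east at 15.6%, under west.
- For south-east I ran the rule on two half charges of partner, which left 73.4% and then 48.9%, and so gave 50.2%.
- The objection was that 10 h of feed against 6.71 h lets the portions overlap, so I took that figure as generous, with west as its floor. My pick stood: south-east.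
- The forecast named south-east, with east 34.7%, north 35.9%, north-east 14.5%, west 41.9% and south-east 51%: “the short partner feed wins”.
- The simulation put south-east first at 46.4%, then west 41.8%, north 34.9%, east 33.0% and north-east 14.2%.
- South-east ended with 0.0167 M of side product against 0.0204 M in west. West kept 57.2% of its substrate, and south-east kept 52.3%, between the two-portion 48.9% and the batch 57.2%.
- On the south-east flask with 0.037 M of substrate, the batch rule with the same split gave 22.2% substrate left. The run held 23.5%, with 2.35% of partner remaining and 72.0% over-reaction product.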